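## Retrosynthetic overview

1. Ring C (the 4-pyranone) is formed last: the ring A 2'-oxygen attacks a β-keto dimethyl acetal under acid (O1–C2 bond) with loss of methanol.
2. Key disconnection, C3–aryl: the trimethoxyphenyl group is moved from C2 to C3 of a chalcone whose α-carbon has been made electrophilic by trivalent iodine (an enolonium equivalent). This replaces the usual aryl-metal coupling to a 3-halochromone or deoxybenzoin assembly; rearrangement, ester cleavage and ring closure share one flask.
3. The chalcone (C2–C3 bond) comes from a Claisen–Schmidt condensation of a ring A methyl ketone with 3,4,5-trimethoxybenzaldehyde; both phenols are acetylated before the oxidant is used.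
4. The ring A ketone (C4–C4a bond) comes from Friedel–Crafts acetylation of methoxyhydroquinone with acetic acid.
5. Rings A and B are bought intact; ring C is the only ring that is built.

Assumption: the target is a planar isoflavone with no stereocentre, so it is achiral and the structure as drawn is its only stereoisomer; no enantioselective step is needed.

## Route

Step 1
Reactants: 1 2-methoxybenzene-1,4-diol (methoxyhydroquinone); 2 acetic acid
Product: 3 1-(2,5-dihydroxy-4-methoxyphenyl)ethan-1-one
Conditions: AcOH (1.2 equiv) in BF3·OEt2 (as solvent), 90 °C, 2 h; then H2O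
Reagents that add atoms: none
Why: Friedel–Crafts (Nencki-type) C-acylation by the BF3–acetic acid complex goes to the one ring carbon that is para to the methoxy group and ortho to a hydroxyl (doubly activated, unhindered), and the product is held as a chelated ortho-hydroxy ketone that resists a second acylation; no stereocentre is formed.

Step 2
Reactants: 3 1-(2,5-dihydroxy-4-methoxyphenyl)ethan-1-one; 4 3,4,5-trimethoxybenzaldehyde
Product: 5 (E)-1-(2,5-dihydroxy-4-methoxyphenyl)-3-(3,4,5-trimethoxyphenyl)prop-2-en-1-one
Conditions: KOH (50% aq., 10 equiv), EtOH (degassed), N2, rt, 48 h; then 2 M HCl, 0 °C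
Reagents that add atoms: none
Why: Claisen–Schmidt aldol condensation of the methyl ketone enolate with a non-enolisable aldehyde, followed by E1cB loss of water, gives only the conjugated E-alkene (thermodynamic control), and exclusion of air keeps the hydroquinone anion from oxidising.

Step 3
Reactants: 5 (E)-1-(2,5-dihydroxy-4-methoxyphenyl)-3-(3,4,5-trimethoxyphenyl)prop-2-en-1-one
Product: 6 (E)-1-(2,5-diacetoxy-4-methoxyphenyl)-3-(3,4,5-trimethoxyphenyl)prop-2-en-1-one
Conditions: Ac2O (3 equiv), pyridine, 4-(dimethylamino)pyridine (cat.), 0 °C to rt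
Reagents that add atoms: acetic anhydride, CC(=O)OC(C)=O
Why: Nucleophile-catalysed O-acylation (acyl transfer through the N-acetylpyridinium ion) esterifies both phenols, which masks the hydroquinone against the oxidant of step 4 and keeps the 2'-oxygen from closing early; the E-alkene is untouched.

Step 4
Reactants: 6 (E)-1-(2,5-diacetoxy-4-methoxyphenyl)-3-(3,4,5-trimethoxyphenyl)prop-2-en-1-one
Product: 10 6-hydroxy-7-methoxy-3-(3,4,5-trimethoxyphenyl)-4H-chromen-4-one, via α-iodanyl ketone 7 (not isolated), via diacetoxy keto acetal 8 (not isolated), via dihydroxy keto acetal 9 (not isolated)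
Conditions: PhI(OH)OTs (1.1 equiv), MeOH, 40 °C; then conc. HCl, reflux
Reagents that add atoms: none
Why: Hypervalent-iodine oxidative 1,2-aryl rearrangement of a chalcone (the trivalent-iodine counterpart of the Tl(NO3)3 isoflavone synthesis) followed by acid-mediated cyclodehydration: methanol adds at the β-carbon while the α-carbon is bonded to trivalent iodine to give the enolonium equivalent 7, whose α-carbon is now electrophilic, the electron-rich trimethoxyphenyl ring shifts from the β- to the α-carbon as iodobenzene leaves (forming the C3–aryl bond) and methanol traps the β-oxocarbenium ion as acetal 8, after which HCl/MeOH cleaves both acetates (9) and the freed 2'-hydroxyl attacks the acetal carbon with loss of two methanol to give the aromatic pyranone; the stereocentres of 7–9 are erased and the target has none.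

## Compound list

1 | 2-methoxybenzene-1,4-diol (methoxyhydroquinone) | COc1cc(O)ccc1O | starting material
2 | acetic acid | CC(=O)O | starting material
3 | 1-(2,5-dihydroxy-4-methoxyphenyl)ethan-1-one | CC(=O)c1cc(O)c(OC)cc1O | intermediate
4 | 3,4,5-trimethoxybenzaldehyde | COc1cc(C=O)cc(OC)c1OC | starting material
5 | (E)-1-(2,5-dihydroxy-4-methoxyphenyl)-3-(3,4,5-trimethoxyphenyl)prop-2-en-1-one | COc1cc(O)c(cc1O)C(=O)/C=C/c1cc(OC)c(OC)c(OC)c1 | intermediate
6 | (E)-1-(2,5-diacetoxy-4-methoxyphenyl)-3-(3,4,5-trimethoxyphenyl)prop-2-en-1-one | COc1cc(OC(C)=O)c(cc1OC(C)=O)C(=O)/C=C/c1cc(OC)c(OC)c(OC)c1 | intermediate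
7 | 1-(2,5-diacetoxy-4-methoxyphenyl)-3-methoxy-2-[phenyl(tosyloxy)-λ3-iodanyl]-3-(3,4,5-trimethoxyphenyl)propan-1-one (mixture of stereoisomers, not isolated; drawn with tosylate as the ligand on iodine) | COc1cc(OC(C)=O)c(cc1OC(C)=O)C(=O)C(I(c1ccccc1)OS(=O)(=O)c1ccc(C)cc1)C(OC)c1cc(OC)c(OC)c(OC)c1 | intermediate
8 | 1-(2,5-diacetoxy-4-methoxyphenyl)-3,3-dimethoxy-2-(3,4,5-trimethoxyphenyl)propan-1-one (racemic, not isolated) | COc1cc(OC(C)=O)c(cc1OC(C)=O)C(=O)C(C(OC)OC)c1cc(OC)c(OC)c(OC)c1 | intermediate
9 | 1-(2,5-dihydroxy-4-methoxyphenyl)-3,3-dimethoxy-2-(3,4,5-trimethoxyphenyl)propan-1-one (racemic, not isolated) | COc1cc(O)c(cc1O)C(=O)C(C(OC)OC)c1cc(OC)c(OC)c(OC)c1 | intermediate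
10 | 6-hydroxy-7-methoxy-3-(3,4,5-trimethoxyphenyl)-4H-chromen-4-one (achiral) | COc1cc2occ(-c3cc(OC)c(OC)c(OC)c3)c(=O)c2cc1O | target

## Step count and risks

Total step count: 4. Longest linear sequence: 4 steps (1 → 3 → 5 → 6 → 10).

The three steps most likely to fail:

**Step 4 (highest risk).** Migration of the ring A aryl group or plain β-methoxylation can compete with the trimethoxyphenyl shift. The iodine reagent can also attack the electron-rich ring B, and an acetate lost too early would expose a hydroquinone to the oxidant. The fallback sets out from 6 and comes back at 10, and rearranges the three-carbon unit without any oxidant being present when the phenols are freed. Compound 6 is epoxidised with dimethyldioxirane in acetone at rt (neutral, so the acetates survive) to racemic trans-(2,5-diacetoxy-4-methoxyphenyl)[3-(3,4,5-trimethoxyphenyl)oxiran-2-yl]methanone F1. BF3·OEt2 in CH2Cl2 at 0 °C opens the benzylic C–O bond and the aroyl group migrates (rearrangement of an α,β-epoxy ketone) to give 3-(2,5-diacetoxy-4-methoxyphenyl)-3-oxo-2-(3,4,5-trimethoxyphenyl)propanal F2. HCl in MeOH at reflux then removes both acetates and cyclodehydrates F2 to 10.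

**Step 2.** The dihydroxy ketone reacts as a poorly enolisable trianion, and its hydroquinone unit is air-sensitive in base. The fallback sets out from 3 and comes back at 6, bypassing 5. Compound 3 is acetylated first (Ac2O, pyridine, 4-(dimethylamino)pyridine) to 1-(2,5-diacetoxy-4-methoxyphenyl)ethan-1-one F3. The condensation with 4 is then run under Lewis acid (BF3·OEt2, 1,4-dioxane, rt), which tolerates aryl acetates and never forms a phenoxide, and gives 6 directly.

**Step 1.** O-acylation, diacylation or oxidative darkening of the free hydroquinone in hot Lewis acid can cut the yield. The fallback sets out from 1 and comes back at 3. Compound 1 is converted (Ac2O, pyridine) into 2-methoxy-1,4-phenylene diacetate F4. A Fries rearrangement in CH3SO3H at 80 °C delivers an acetyl group to the carbon para to the methoxy group, giving 1-(5-acetoxy-2-hydroxy-4-methoxyphenyl)ethan-1-one F5. HCl in MeOH then removes the remaining acetate to give 3.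

Further compounds
F1 | step 4 | (2,5-diacetoxy-4-methoxyphenyl)[(2R*,3S*)-3-(3,4,5-trimethoxyphenyl)oxiran-2-yl]methanone (racemic trans; one enantiomer drawn) | COc1cc(OC(C)=O)c(cc1OC(C)=O)C(=O)[C@@H]1O[C@H]1c1cc(OC)c(OC)c(OC)c1
F2 | step 4 | 3-(2,5-diacetoxy-4-methoxyphenyl)-3-oxo-2-(3,4,5-trimethoxyphenyl)propanal (racemic, enolisable) | COc1cc(OC(C)=O)c(cc1OC(C)=O)C(=O)C(C=O)c1cc(OC)c(OC)c(OC)c1
F3 | step 2 | 1-(2,5-diacetoxy-4-methoxyphenyl)ethan-1-one | CC(=O)c1cc(OC(C)=O)c(OC)cc1OC(C)=O
F4 | step 1 | 2-methoxy-1,4-phenylene diacetate | COc1cc(OC(C)=O)ccc1OC(C)=O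
F5 | step 1 | 1-(5-acetoxy-2-hydroxy-4-methoxyphenyl)ethan-1-one | CC(=O)c1cc(OC(C)=O)c(OC)cc1O
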